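**Retrosynthetic overview**
1. Removing the C15 silyl ether, the C8 isobutyrate and the C11=C13 methylene group leads from target 26 back to the saturated trans-6,12-lactone alcohol 20.
2. The strategy rests on one feature. C7 is the β-carbon of the lactone carbonyl (C12–C11–C7) and is bonded to the carbinol carbon C8. C7–C8 is therefore the bond a C8 ketyl forms on adding to a C7=C11 butenolide, and cutting it opens the ten-membered carbocycle (ring A) to aldehyde 19.
3. In 19 the butenolide (ring C) comes from ring-closing metathesis of a C6 acrylate. The furanone (ring B) comes from gold-catalysed cyclisation of an α′-hydroxy ynone, and C3–C4 from Sonogashira coupling of iodide 14 with ynone 8.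
4. C10 derives from (S)-lactic acid by self-regeneration of stereocentres and C6 from a Sharpless kinetic resolution. The cis C3/C6 geometry on C4=C5 comes from a hydroxyl-directed trans-hydroalumination–iodination.
5. Rings form in the order B (step 12), C (step 13), A (step 15).

Key step: step 15

Remark: germacrane numbering of the target is used for all intermediates. C1 is the ketone, C2=C3 the furanone alkene, and oxygen bridges C3 and C10. C4=C5 carries C15 on C4. C6–O is the lactone oxygen and C8–O the ester oxygen. C9 is a CH2 group, C10 is quaternary and carries the methyl C14, C12 is the lactone carbonyl, and C11=C13 is the exocyclic methylene.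

**Step 1**
Reactants: 1 (S)-lactic acid
Product: 2 (2S,5S)-2-tert-butyl-5-methyl-1,3-dioxolan-4-one
Conditions: t-BuCHO, TsOH·H2O (cat.), H2SO4 (cat.), pentane, reflux, Dean–Stark; recrystallisation from pentane/Et2O, −78 °C
Reagents that add atoms: pivalaldehyde CC(C)(C)C=O
Why: Acid-catalysed acetalisation (first stage of the self-regeneration of stereocentres), in which the lactate centre directs the new acetal centre to the cis isomer, which should be obtained pure by crystallisation.

**Step 2**
Reactants: 2 (2S,5S)-2-tert-butyl-5-methyl-1,3-dioxolan-4-one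
Product: 3 (2S,5R)-5-allyl-2-tert-butyl-5-methyl-1,3-dioxolan-4-one
Conditions: LiN(i-Pr)2 (LDA), THF, −78 °C; allyl bromide, −78 → −20 °C
Reagents that add atoms: allyl bromide C=CCBr
Why: Diastereoselective enolate alkylation, in which the planar lithium enolate is attacked anti to the tert-butyl group, so allyl takes the place of the former hydrogen and fixes C10 as R.

**Step 3**
Reactants: 3 (2S,5R)-5-allyl-2-tert-butyl-5-methyl-1,3-dioxolan-4-one
Product: 5 (2S,5R)-2-tert-butyl-5-(2,2-dimethoxyethyl)-5-methyl-1,3-dioxolan-4-one, via dioxolanone aldehyde 4 (not isolated)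
Conditions: O3, CH2Cl2, −78 °C; Me2S, → rt; then HC(OMe)3, PPTS (cat.), MeOH, rt
Reagents that add atoms: trimethyl orthoformate COC(OC)OC; ozone [O-][O+]=O (oxygen of intermediate 4 only)
Why: Ozonolysis with reductive work-up followed by acid-catalysed acetalisation stores the future C8 aldehyde as a dimethyl acetal, and the dioxolanone has no other oxidisable site and should withstand PPTS.

**Step 4**
Reactants: 5 (2S,5R)-2-tert-butyl-5-(2,2-dimethoxyethyl)-5-methyl-1,3-dioxolan-4-one
Product: 6 (2R)-2-hydroxy-N,4,4-trimethoxy-N,2-dimethylbutanamide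
Conditions: MeNH(OMe)·HCl, i-PrMgCl, THF, −20 → 0 °C
Reagents that add atoms: N,O-dimethylhydroxylamine hydrochloride CNOC.Cl
Why: Weinreb aminolysis, in which the magnesium amide opens the activated acylal-type carbonyl and the hemiacetal alkoxide sheds pivalaldehyde, leaving the quaternary centre untouched.

**Step 5**
Reactants: 6 (2R)-2-hydroxy-N,4,4-trimethoxy-N,2-dimethylbutanamide
Product: 7 (2R)-N,4,4-trimethoxy-N,2-dimethyl-2-(trimethylsilyloxy)butanamide
Conditions: TMSCl, imidazole, DMF, rt
Reagents that add atoms: chlorotrimethylsilane C[Si](C)(C)Cl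
Why: Silyl ether formation under triflate-free conditions covers the tertiary C10 hydroxyl, so that it cannot cyclise onto the ynone too early, and leaves the acetal intact.

**Step 6**
Reactants: 7 (2R)-N,4,4-trimethoxy-N,2-dimethyl-2-(trimethylsilyloxy)butanamide
Product: 8 (4R)-6,6-dimethoxy-4-methyl-4-(trimethylsilyloxy)hex-1-yn-3-one
Conditions: HC≡CMgBr (0.5 M in THF), THF, 0 °C; inverse quench into ice-cold aq. NaH2PO4
Reagents that add atoms: ethynylmagnesium bromide C#C[Mg]Br
Why: Weinreb ketone synthesis, in which the chelated tetrahedral intermediate stops the addition at the ketone and the cold buffered quench keeps the released amine from adding to the terminal ynone.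

**Step 7**
Reactants: 9 tert-butyldimethyl(prop-2-yn-1-yloxy)silane; 10 (E)-crotonaldehyde
Product: 11 rac-(5E)-1-(tert-butyldimethylsilyloxy)hept-5-en-2-yn-4-ol
Conditions: n-BuLi, THF, −78 °C; then 10, −78 °C; aq. NH4Cl
Reagents that add atoms: none
Why: 1,2-Addition of a lithium acetylide to an enal joins C5 to C6, and the racemic carbinol is resolved in the next step.

**Step 8**
Reactants: 11 rac-(5E)-1-(tert-butyldimethylsilyloxy)hept-5-en-2-yn-4-ol
Product: 12 (4S,5E)-1-(tert-butyldimethylsilyloxy)hept-5-en-2-yn-4-ol
Conditions: Ti(OiPr)4 (cat.), L-(+)-DIPT (cat.), t-BuOOH (0.6 equiv), 4 Å MS, CH2Cl2, −20 °C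
Reagents that add atoms: none
Why: Sharpless kinetic resolution, in which L-(+)-DIPT causes the (R)-carbinol of an E-propenyl carbinol to be epoxidised much faster, so the (S)-alcohol (future C6) should be recovered enantioenriched once the reaction is taken slightly past half conversion.

**Step 9**
Reactants: 12 (4S,5E)-1-(tert-butyldimethylsilyloxy)hept-5-en-2-yn-4-ol
Product: 13 (2Z,4S,5E)-1-(tert-butyldimethylsilyloxy)-2-iodohepta-2,5-dien-4-ol
Conditions: NaAlH2(OCH2CH2OMe)2 (Red-Al), THF, 0 °C; EtOAc; then I2, THF, −78 → 0 °C
Reagents that add atoms: iodine II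
Why: Hydroxyl-directed trans-hydroalumination with iodinolysis, in which the C6 alkoxide delivers hydride to C5 and holds aluminium on C4 in a five-membered ring, so iodine ends up on C4 cis to C6, and the low temperature suppresses β-elimination of the silyloxide.

**Step 10**
Reactants: 13 (2Z,4S,5E)-1-(tert-butyldimethylsilyloxy)-2-iodohepta-2,5-dien-4-ol
Product: 14 (2Z,4S,5E)-1-(tert-butyldimethylsilyloxy)-2-iodohepta-2,5-dien-4-yl acrylate
Conditions: acryloyl chloride, i-Pr2NEt, DMAP (cat.), CH2Cl2, −20 → 0 °C
Reagents that add atoms: acryloyl chloride C=CC(=O)Cl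
Why: DMAP-catalysed O-acylation brings in C11 and C12 and also blocks the C6 oxygen, which as a free cis-enynol hydroxyl would later cyclise onto the alkyne to give a furan.

**Step 11**
Reactants: 14 (2Z,4S,5E)-1-(tert-butyldimethylsilyloxy)-2-iodohepta-2,5-dien-4-yl acrylate; 8 (4R)-6,6-dimethoxy-4-methyl-4-(trimethylsilyloxy)hex-1-yn-3-one
Product: 15 (2E,4S,5E)-1-(tert-butyldimethylsilyloxy)-2-[(4R)-6,6-dimethoxy-4-methyl-3-oxo-4-(trimethylsilyloxy)hex-1-yn-1-yl]hepta-2,5-dien-4-yl acrylate (geometry unchanged, alkyne cis to C6; only the descriptor changes)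
Conditions: PdCl2(PPh3)2 (5 mol%), CuI (10 mol%), i-Pr2NEt, degassed THF, 0 °C → rt
Reagents that add atoms: none
Why: Sonogashira coupling forms C3–C4 with retention of the alkene geometry, because oxidative addition of zerovalent palladium into the vinyl C–I bond is far faster than ionisation of the allylic ester and the hindered amine does not add to the ynone.

**Step 12**
Reactants: 15 enynone acrylate from step 11
Product: 17 (2Z,4S,5E)-1-(tert-butyldimethylsilyloxy)-2-[(5R)-5-(2,2-dimethoxyethyl)-5-methyl-4-oxo-4,5-dihydrofuran-2-yl]hepta-2,5-dien-4-yl acrylate, via hydroxy ynone 16 (not isolated)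
Conditions: PPTS (cat.), MeOH, 0 °C; concentration; then [(4-CF3C6H4)3P]AuCl (5 mol%), AgOTf (5 mol%), toluene, rt
Reagents that add atoms: none
Why: Mild methanolysis of the tertiary TMS ether followed by the gold-catalysed 5-endo-dig cycloisomerisation of a γ-hydroxyalkynone closes ring B as the 3(2H)-furanone by attack of the C10 hydroxyl on C3, without touching C10.

**Step 13**
Reactants: 17 furanone acrylate from step 12
Product: 18 (5S)-5-{(1Z)-3-(tert-butyldimethylsilyloxy)-2-[(5R)-5-(2,2-dimethoxyethyl)-5-methyl-4-oxo-4,5-dihydrofuran-2-yl]prop-1-en-1-yl}furan-2(5H)-one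
Conditions: second-generation Grubbs catalyst (H2IMes)(PCy3)Cl2Ru=CHPh (5–10 mol%), 1,4-benzoquinone (10 mol%), CH2Cl2 (5 mM), reflux
Reagents that add atoms: none
Why: Ring-closing metathesis of the acrylate with the propenyl group closes ring C under neutral conditions, so the C6–H, which becomes acidic once it is γ to the butenolide and vinylogous to C1=O, never meets a base.

**Step 14**
Reactants: 18 butenolide acetal from step 13
Product: 19 2-[(2R)-5-{(1Z)-3-(tert-butyldimethylsilyloxy)-1-[(2S)-5-oxo-2,5-dihydrofuran-2-yl]prop-1-en-2-yl}-2-methyl-3-oxo-2,3-dihydrofuran-2-yl]acetaldehyde (furanone aldehyde with Z-alkenyl butenolide)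
Conditions: TsOH·H2O (10 mol%), acetone/H2O (20:1), 0 °C → rt; used crude at once
Reagents that add atoms: water O
Why: Acid-catalysed acetal hydrolysis frees the C8 aldehyde, since an aliphatic dimethyl acetal is cleaved faster than a primary TBS ether and acid does not enolise C6 or trigger β-elimination of the furanone oxygen as a base would.

**Step 15**
Reactants: 19 furanone aldehyde with Z-alkenyl butenolide
Product: 20 (4Z,6R,7R,8R,10R)-15-O-TBS furanone-bridged ten-membered 8-alcohol with saturated trans-fused 6,12-lactone (C11 is CH2)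
Conditions: SmI2 (0.1 M in THF, 2.2–2.5 equiv, syringe pump), t-BuOH (3 equiv), THF (1–2 mM in 19), −78 → −20 °C; cold aq. NH4Cl/Na2S2O3
Reagents that add atoms: none
Why: Proposed new method: SmI2 reduces the C8 aldehyde reversibly to a samarium ketyl, the ketyl carbon adds to C7 (the β-carbon of the C7=C11–C12 butenolide), and a second SmI2 turns the C11 radical into a trivalent samarium enolate that t-BuOH protonates to the C11 methylene group. The closest known reaction type is the SmI2 ketyl–olefin cyclisation of aldehydes onto α,β-unsaturated esters and lactones, established for five- to eight-membered rings, together with intermolecular ketyl additions to 2(5H)-furanones, whereas a ten-membered closure has not been shown. Ring A (ten-membered, or nine-membered if counted through the furanone oxygen) closes in the exo-trig mode with C11 left outside the new ring, and the entropic cost is lowered because the planar furanone and the cis C4=C5 alkene already fix most of the tether. C7 is controlled by C6, since the ketyl should attack the butenolide face anti to the C5 alkenyl substituent, the usual sense for 5-substituted 2(5H)-furanones, which gives the trans-fused lactone with H6 and H7 anti. C8 is controlled by the staggered transition state in which C9 lies anti to C6, H8 takes the crowded sector between C6 and C11, and the bulky O–Sm group points outward, anti to C7–C11 and away from the developing enolate, which gives 8R; one samarium bridging the ketyl oxygen and the lactone carbonyl does not fit this geometry, so chelation is not relied on. The step needs reduction of the aldehyde and capture by the butenolide in preference to electron transfer to the furanone dienone (whose C10–O and allylic C6–O bonds could leave reductively) and in preference to pinacol coupling; this is secured in the substrate by the vinylogous-ester character of C1=O and the strong acceptor ability of the butenolide, and supported by HMPA-free SmI2 added slowly to a cold millimolar solution so that reductant never accumulates.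

**Step 16**
Reactants: 20 saturated trans-lactone 8-alcohol
Product: 21 C11-(dimethylaminomethyl) derivative of 20 (C11 configuration of no consequence)
Conditions: LiN(i-Pr)2 (LDA, 3.2 equiv), THF, −78 °C; CH2=NMe2 I (Eschenmoser's salt, 5 equiv), −78 → −20 °C; aq. NH4Cl at −20 °C
Reagents that add atoms: Eschenmoser's salt C=[N+](C)C.[I-]
Why: Mannich reaction of the alkoxide–enolate dianion, in which C11–H2 is the only kinetically accessible carbonyl α-position (C10 is quaternary), the enolised lactone cannot be attacked by the C8 alkoxide, and the new C11 centre is erased in step 17.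

**Step 17**
Reactants: 21 C11-(dimethylaminomethyl) lactone
Product: 23 15-O-TBS 8-hydroxy α-methylene lactone (4Z,6R,7R,8R,10R), via ammonium iodide 22 (not isolated)
Conditions: MeI, THF, rt; then aq. NaHCO3, CH2Cl2, rt
Reagents that add atoms: iodomethane CI (methyl group of intermediate 22 only)
Why: Exhaustive N-methylation followed by a Hofmann-type E1cB elimination under bicarbonate installs C11=C13 without affecting the four stereocentres.

**Step 18**
Reactants: 23 15-O-TBS 8-hydroxy α-methylene lactone; 24 isobutyryl chloride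
Product: 25 15-O-TBS ether of the target
Conditions: pyridine, DMAP (cat.), CH2Cl2, 0 °C → rt
Reagents that add atoms: none
Why: DMAP-catalysed esterification acylates the only free hydroxyl (C8) with retention, and any addition of DMAP to the methylene lactone is reversible.

**Step 19**
Reactants: 25 15-O-TBS ether of the target
Product: 26 (4Z,6R,7R,8R,10R)-15-hydroxy-8-isobutyryloxy-1-oxo-3,10-epoxygermacra-2,4,11(13)-trien-12,6-olide (CNP0176924.3)
Conditions: HF·pyridine, THF, 0 °C → rt (plastic vessel)
Reagents that add atoms: none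
Why: Fluoride-mediated desilylation under mildly acidic conditions frees the primary allylic alcohol and spares the ester, the methylene lactone and the furanone.

**Compound list**
1 | (S)-lactic acid | C[C@H](O)C(=O)O | starting material
2 | (2S,5S)-2-tert-butyl-5-methyl-1,3-dioxolan-4-one | C[C@@H]1O[C@H](C(C)(C)C)OC1=O | intermediate
3 | (2S,5R)-5-allyl-2-tert-butyl-5-methyl-1,3-dioxolan-4-one | C[C@]1(CC=C)O[C@H](C(C)(C)C)OC1=O | intermediate
4 | (2S,5R)-2-tert-butyl-5-methyl-5-(2-oxoethyl)-1,3-dioxolan-4-one | C[C@]1(CC=O)O[C@H](C(C)(C)C)OC1=O | intermediate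
5 | (2S,5R)-2-tert-butyl-5-(2,2-dimethoxyethyl)-5-methyl-1,3-dioxolan-4-one | C[C@]1(CC(OC)OC)O[C@H](C(C)(C)C)OC1=O | intermediate
6 | (2R)-2-hydroxy-N,4,4-trimethoxy-N,2-dimethylbutanamide | CON(C)C(=O)[C@@](C)(CC(OC)OC)O | intermediate
7 | (2R)-N,4,4-trimethoxy-N,2-dimethyl-2-(trimethylsilyloxy)butanamide | CON(C)C(=O)[C@@](C)(CC(OC)OC)O[Si](C)(C)C | intermediate
8 | (4R)-6,6-dimethoxy-4-methyl-4-(trimethylsilyloxy)hex-1-yn-3-one | C#CC(=O)[C@@](C)(CC(OC)OC)O[Si](C)(C)C | intermediate
9 | tert-butyldimethyl(prop-2-yn-1-yloxy)silane | C#CCO[Si](C)(C)C(C)(C)C | starting material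
10 | (E)-crotonaldehyde | C/C=C/C=O | starting material
11 | rac-(5E)-1-(tert-butyldimethylsilyloxy)hept-5-en-2-yn-4-ol | C/C=C/C(O)C#CCO[Si](C)(C)C(C)(C)C | intermediate
12 | (4S,5E)-1-(tert-butyldimethylsilyloxy)hept-5-en-2-yn-4-ol | C/C=C/[C@H](O)C#CCO[Si](C)(C)C(C)(C)C | intermediate
13 | (2Z,4S,5E)-1-(tert-butyldimethylsilyloxy)-2-iodohepta-2,5-dien-4-ol | C/C=C/[C@H](O)/C=C(/CO[Si](C)(C)C(C)(C)C)I | intermediate
14 | (2Z,4S,5E)-1-(tert-butyldimethylsilyloxy)-2-iodohepta-2,5-dien-4-yl acrylate | C/C=C/[C@H](OC(=O)C=C)/C=C(/CO[Si](C)(C)C(C)(C)C)I | intermediate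
15 | enynone acrylate, (6S,10R), alkyne cis to C6, 10-OTMS, C8 dimethyl acetal | C/C=C/[C@H](OC(=O)C=C)/C=C(/CO[Si](C)(C)C(C)(C)C)C#CC(=O)[C@@](C)(CC(OC)OC)O[Si](C)(C)C | intermediate
16 | α′-hydroxy ynone (10-OH analogue of 15) | C/C=C/[C@H](OC(=O)C=C)/C=C(/CO[Si](C)(C)C(C)(C)C)C#CC(=O)[C@@](C)(CC(OC)OC)O | intermediate
17 | furanone acrylate, (4Z,6S,10R), C8 dimethyl acetal | C/C=C/[C@H](OC(=O)C=C)/C=C(/CO[Si](C)(C)C(C)(C)C)C1=CC(=O)[C@@](C)(CC(OC)OC)O1 | intermediate
18 | furanone butenolide, (4Z,6S,10R), C8 dimethyl acetal | COC(OC)C[C@@]1(C)OC(/C(CO[Si](C)(C)C(C)(C)C)=C\[C@H]2OC(=O)C=C2)=CC1=O | intermediate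
19 | furanone aldehyde with Z-alkenyl butenolide, (4Z,6S,10R) | O=CC[C@@]1(C)OC(/C(CO[Si](C)(C)C(C)(C)C)=C\[C@H]2OC(=O)C=C2)=CC1=O | intermediate
20 | furanone-bridged ten-membered 8-alcohol with saturated trans-lactone, (4Z,6R,7R,8R,10R) | O=C1C[C@H]2[C@H](O1)/C=C(/CO[Si](C)(C)C(C)(C)C)C3=CC(=O)[C@@](C)(C[C@H]2O)O3 | intermediate
21 | C11-(dimethylaminomethyl) derivative of 20 | O=C1C(CN(C)C)[C@H]2[C@H](O1)/C=C(/CO[Si](C)(C)C(C)(C)C)C3=CC(=O)[C@@](C)(C[C@H]2O)O3 | intermediate
22 | trimethylammonium iodide of 21 | O=C1C(C[N+](C)(C)C)[C@H]2[C@H](O1)/C=C(/CO[Si](C)(C)C(C)(C)C)C3=CC(=O)[C@@](C)(C[C@H]2O)O3.[I-] | intermediate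
23 | 15-O-TBS 8-hydroxy α-methylene lactone, (4Z,6R,7R,8R,10R) | C=C1C(=O)O[C@@H]2/C=C(/CO[Si](C)(C)C(C)(C)C)C3=CC(=O)[C@@](C)(C[C@@H](O)[C@@H]12)O3 | intermediate
24 | isobutyryl chloride | CC(C)C(=O)Cl | starting material
25 | 15-O-TBS ether of the target | C=C1C(=O)O[C@@H]2/C=C(/CO[Si](C)(C)C(C)(C)C)C3=CC(=O)[C@@](C)(C[C@@H](OC(=O)C(C)C)[C@@H]12)O3 | intermediate
26 | CNP0176924.3 | C=C1C(=O)O[C@@H]2/C=C(/CO)C3=CC(=O)[C@@](C)(C[C@@H](OC(=O)C(C)C)[C@@H]12)O3 | target

**Total step count:** 19. **Longest linear sequence:** 15 steps (steps 1–6 and 11–19).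

**Steps most likely to fail**

1. **Step 15** (bears the label).
   - What may go wrong: The ketyl may be reduced on to the primary alcohol, or couple intermolecularly, before it reaches C7. Electron transfer to the dienone may expel the allylic C6 carboxylate or cleave C10–O. Attack on the wrong butenolide face, or through the wrong ketyl rotamer, may erode control at C7 and C8. The trivalent samarium alkoxide at C8 may also translactonise.

2. **Step 16.**
   - What may go wrong: The C8 alkoxide may attack C12 before or after enolisation and shift the lactone from O6 to O8. The amide base may also deprotonate C6–H, which is vinylogous to C1=O, causing epimerisation or alkene migration.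
   - Fallback, from 20 back to the route at 23: The alkoxide is avoided altogether. Silylation (TESOTf, 2,6-lutidine, CH2Cl2, −78 °C) would give the 8-O-triethylsilyl ether F1. Mono-enolisation (LDA, 1.2 equiv, THF, −78 °C) and Eschenmoser's salt would give the Mannich base F2. MeI would give the ammonium iodide F3, and aq. NaHCO3 the 8-O-TES α-methylene lactone F4. Selective cleavage of the secondary TES ether beside the primary TBS ether (PPTS, MeOH/CH2Cl2, 0 °C) returns 23.

3. **Step 11.**
   - What may go wrong: The electron-poor terminal ynone may take up the amine by conjugate addition or homocouple at copper. Zerovalent palladium may ionise the bis-allylic acrylate, with loss of configuration at C6.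
   - Fallback, from 7 (with 14) back to the route at 15: Lithium (tributylstannyl)acetylide (ethynyltributylstannane, LDA, THF, −78 °C) would convert Weinreb amide 7 into the stannyl ynone F5. This is joined to iodide 14 in a base-free and copper-free Stille coupling (Pd2(dba)3, AsPh3, DMF, rt) to give 15, so the terminal ynone 8 is not needed.

**Further compounds**
F1 | step 16 | 8-O-triethylsilyl ether of 20 | O=C1C[C@H]2[C@H](O1)/C=C(/CO[Si](C)(C)C(C)(C)C)C3=CC(=O)[C@@](C)(C[C@H]2O[Si](CC)(CC)CC)O3
F2 | step 16 | C11-(dimethylaminomethyl) derivative of F1 | O=C1C(CN(C)C)[C@H]2[C@H](O1)/C=C(/CO[Si](C)(C)C(C)(C)C)C3=CC(=O)[C@@](C)(C[C@H]2O[Si](CC)(CC)CC)O3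
F3 | step 16 | trimethylammonium iodide of F2 | O=C1C(C[N+](C)(C)C)[C@H]2[C@H](O1)/C=C(/CO[Si](C)(C)C(C)(C)C)C3=CC(=O)[C@@](C)(C[C@H]2O[Si](CC)(CC)CC)O3.[I-]
F4 | step 16 | 8-O-TES, 15-O-TBS α-methylene lactone | C=C1C(=O)O[C@@H]2/C=C(/CO[Si](C)(C)C(C)(C)C)C3=CC(=O)[C@@](C)(C[C@@H](O[Si](CC)(CC)CC)[C@@H]12)O3
F5 | step 11 | (4R)-6,6-dimethoxy-4-methyl-1-(tributylstannyl)-4-(trimethylsilyloxy)hex-1-yn-3-one | CCCC[Sn](CCCC)(CCCC)C#CC(=O)[C@@](C)(CC(OC)OC)O[Si](C)(C)C
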